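All runs were generated by integration with made-up constants; the scatter is artificial.

If each product takes up one nucleophile, then product, as a fraction of the electrophile charged, cannot rise above the nucleophile charge divided by the electrophile charge. Where that ratio exceeds one, the whole electrophile charge is the limit instead.

| flask | electrophile | nucleophile | remark | time |
|---|---|---|---|---|
| birch | 0.19 M | 0.24 M (fed, over 25 h) | run made earlier |  |
| cedar | 0.28 M | 0.24 M (fed, over 25 h) | run made earlier |  |
| elm | 0.53 M | 0.24 M (fed, over 25 h) | run made earlier |  |
| beta | 0.50 M | 0.240 M | everything together at the start | 25 h |
| delta | 0.16 M | 0.240 M (fed, over 25 h) |  | 25 h |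

| run | time / h | product / % |
|---|---|---|
| birch | 3.00 | 4.7 |
| birch | 8.00 | 18.4 |
| birch | 15.0 | 35.8 |
| birch | 25.0 | 52.3 |
| cedar | 3.00 | 3.1 |
| cedar | 8.00 | 12.5 |
| cedar | 15.0 | 28.5 |
| cedar | 25.0 | 46.0 |
| elm | 3.00 | 1.6 |
| elm | 8.00 | 10.5 |
| elm | 15.0 | 20.2 |
| elm | 25.0 | 36.6 |

(scatter of a reading: 1 percentage point)



* which of the two ends with the higher amount of product, in percent of the electrophile charged ("neither" if they lie within 2 percentage points) (beta / delta / neither)
* product at the end, in percent of the electrophile charged, beta
* product at the end, in percent of the electrophile charged, delta

Work out this ratio first for beta, and call it the ceiling: 48.0%. The nucleophile is therefore the limiting reagent in beta.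

Now set beta beside elm, which looks nearly the same, with 0.53 M of electrophile against 0.50 M and the same nucleophile charge. Elm has a ceiling of 45.3%. Elm's reading at 25.0 h is 36.6%, which is 80.8% of that ceiling, with its nucleophile fed steadily up to that time. Beta has its whole charge from the start, where elm took 25 h to receive it; expect beta to use at least the same share of its ceiling. Take this as an estimate, not a bound: beta between 38.8% and 48.0%.

Next set delta beside birch. Their ratios are 1.50 and 1.26, so the ceiling of each is the whole electrophile charge. Birch reached 52.3%, and delta has more nucleophile per electrophile, so expect delta near that reading or a little above it. Because the birch reading stands 4.3 percentage points above beta's ceiling, name delta as the winner.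

The forecast also names delta, with 55% for delta and 36% for beta, “with wide uncertainty”. Its figure for beta lies below the bracket reckoned here.

The flasks give delta as the winner, with 55.0% for delta and 44.8% for beta, which is 93.3% of beta's ceiling.

    nucleophile + acid set free ⇌ protonated nucleophile, settled at all times (K = 73.8 /M)
    electrophile + nucleophile → acid set free + product (k = 2.67 × 10⁻⁴ /M/s)
    electrophile + acid set free ⇌ idle adduct, settled at all times (K = 740 /M)

Now apply the same reckoning to a neighbour of delta, fed in the same way but charged with 0.060 M of nucleophile. Its ratio of 0.375 equiv puts the nucleophile in the limiting place, and its ceiling is 37.5%. The neighbour ends at 23.8% after 25.0 h, which is 63.5% of that ceiling. Of its electrophile, 53% is still unbound and 22.8% sits as idle adduct, while 35% of its nucleophile is still unbound.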